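**Retrosynthetic overview**
1. Target 26 ⇐ 15‑O‑TBDPS labda‑8(17),13E‑diene‑3β,19‑diol 23 by chemoselective C19 oxidation, 3‑O‑acetylation and desilylation.
2. Decalin 23 ⇐ one cationic epoxy‑polyene bicyclisation of acyclic epoxide 21. Ring A closes first (C4–C5), then ring B (C9–C10); an allylsilane terminates the cascade as the 8(17)‑alkene. C3, C4, C5, C9 and C10 are set in this step.
3. Epoxide 21 ⇐ Sharpless epoxidation of (2Z)‑allylic alcohol 19 ⇐ β‑oxido‑ylide olefination of trienal 13. The Z‑CH2O group becomes the axial C19.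
4. Trienal 13 ⇐ two cycles of vinyl‑Grignard addition and Claisen rearrangement from aldehyde 4 ⇐ geraniol.

Assumption: the SMILES is read as the normal‑series labdane 3β‑acetoxy‑15‑hydroxylabda‑8(17),13E‑dien‑19‑al, (3S,4R,5R,9S,10R); labdane numbering is used for the bicyclic compounds and in the Why lines.

**Route**

Step 1
Reactants: 1 geraniol
Product: 2 tert-butyl{[(2E)-3,7-dimethylocta-2,6-dien-1-yl]oxy}diphenylsilane
Conditions: TBDPSCl, imidazole, DMF, 0 °C → rt
Reagents that add atoms: tert‑butyl(chloro)diphenylsilane, CC(C)(C)[Si](Cl)(c1ccccc1)c1ccccc1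
Why: Standard silylation of a primary alcohol; the acid‑, base‑ and Lewis‑acid‑stable TBDPS ether carries O15 to the last step.

Step 2
Reactants: 2 geranyl TBDPS ether
Product: 4 (4E)-6-[(tert-butyldiphenylsilyl)oxy]-4-methylhex-4-enal, via 6,7-epoxide 3 (not isolated)
Conditions: mCPBA, CH2Cl2, 0 °C; then H5IO6, THF/H2O, 0 °C → rt (same flask)
Reagents that add atoms: meta‑chloroperoxybenzoic acid, O=C(OO)c1cccc(Cl)c1
Why: Prilezhaev epoxidation prefers the distal alkene because the 2,3‑alkene is deactivated by the allylic silyloxy group, and periodic acid cleaves the epoxide to the aldehyde with loss of acetone.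

Step 3
Reactants: 4 aldehyde; 5 (2-bromoallyl)trimethylsilane
Product: 6 (6E)-8-[(tert-butyldiphenylsilyl)oxy]-6-methyl-2-[(trimethylsilyl)methyl]octa-1,6-dien-3-ol (racemic)
Conditions: 5, Mg, THF, reflux; then 4, THF, −78 → 0 °C; aq. NH4Cl
Reagents that add atoms: (2‑bromoallyl)trimethylsilane 5, C=C(Br)C[Si](C)(C)C
Why: Grignard addition of the 2‑(silylmethyl)vinyl unit installs C8, C7 and the C17–Si terminator carbon; the carbinol centre is racemic on purpose because the next step destroys it.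

Step 4
Reactants: 6 allylic alcohol; 7 vinyl acetate
Product: 9 (4Z,8E)-10-[(tert-butyldiphenylsilyl)oxy]-8-methyl-4-[(trimethylsilyl)methyl]deca-4,8-dienal, via allyl vinyl ether 8 (not isolated)
Conditions: [Ir(cod)Cl]2 (1 mol %), Na2CO3 (0.6 equiv), vinyl acetate, toluene, 100 °C; then 130 °C
Reagents that add atoms: vinyl acetate 7, C=COC(C)=O
Why: Ir‑catalysed transfer vinylation followed by Claisen rearrangement through a chair with the C9 substituent equatorial gives the trisubstituted allylsilane with C7 trans to C11 (4Z by CIP), under non‑acidic conditions that spare the allylsilane.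

Step 5
Reactants: 9 dienal; 10 isopropenylmagnesium bromide
Product: 11 (6Z,10E)-12-[(tert-butyldiphenylsilyl)oxy]-2,10-dimethyl-6-[(trimethylsilyl)methyl]dodeca-1,6,10-trien-3-ol (racemic)
Conditions: isopropenylMgBr, THF, −78 → 0 °C; aq. NH4Cl
Reagents that add atoms: isopropenylmagnesium bromide 10, C=C(C)[Mg]Br
Why: Grignard addition to the aldehyde gives the 2‑methylallylic alcohol needed for the second Claisen; the carbinol centre is again transient.

Step 6
Reactants: 11 allylic alcohol; 7 vinyl acetate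
Product: 13 (4E,8Z,12E)-14-[(tert-butyldiphenylsilyl)oxy]-4,12-dimethyl-8-[(trimethylsilyl)methyl]tetradeca-4,8,12-trienal, via allyl vinyl ether 12 (not isolated)
Conditions: [Ir(cod)Cl]2 (1 mol %), Na2CO3 (0.6 equiv), vinyl acetate, toluene, 100 °C; then 130 °C
Reagents that add atoms: vinyl acetate 7, C=COC(C)=O
Why: The same transfer vinylation and chair Claisen rearrangement builds the (E)‑C5=C10 alkene and delivers C3 as the aldehyde.

Step 7
Reactants: 13 trienal; 14 ethyltriphenylphosphonium bromide; 15 formaldehyde (from paraformaldehyde)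
Product: 19 (2Z,6E,10Z,14E)-16-[(tert-butyldiphenylsilyl)oxy]-2,6,14-trimethyl-10-[(trimethylsilyl)methyl]hexadeca-2,6,10,14-tetraen-1-ol, via lithio betaine 16 (not isolated), via β-oxido ylide 17 (not isolated), via dioxido phosphonium adduct 18 (not isolated)
Conditions: 14, n‑BuLi, THF, 0 °C; 13, −78 °C; n‑BuLi, −78 → −25 °C; (CH2O)n, −25 °C → rt
Reagents that add atoms: ethyltriphenylphosphonium bromide 14, CC[P+](c1ccccc1)(c1ccccc1)c1ccccc1.[Br-]; formaldehyde 15, C=O
Why: Wittig reaction in its β‑oxido‑ylide variant (Corey–Schlosser): the betaine is deprotonated and trapped by formaldehyde, and loss of Ph3PO with the first aldehyde's oxygen gives the 2‑methylallylic alcohol with CH2OH cis to the chain (2Z).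

Step 8
Reactants: 19 (2Z)-allylic alcohol
Product: 20 {(2R,3S)-3-[(3E,7Z,11E)-13-[(tert-butyldiphenylsilyl)oxy]-3,11-dimethyl-7-[(trimethylsilyl)methyl]trideca-3,7,11-trien-1-yl]-2-methyloxiran-2-yl}methanol
Conditions: Ti(OiPr)4 (10 mol %), D‑(−)‑diethyl tartrate (12 mol %), t‑BuOOH, 4 Å MS, CH2Cl2, −20 °C
Reagents that add atoms: tert‑butyl hydroperoxide, CC(C)(C)OO
Why: Sharpless asymmetric epoxidation is directed by the hydroxyl, so only the allylic alcohol alkene reacts, and D‑(−)‑tartrate gives the (2R,3S)‑oxirane (about 90–95 % ee expected for a 2‑methyl‑Z substrate); this sets the absolute configuration of the route.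

Step 9
Reactants: 20 epoxy alcohol
Product: 21 triethylsilyl ether of 20
Conditions: TESCl, imidazole, CH2Cl2, 0 °C
Reagents that add atoms: chlorotriethylsilane, CC[Si](Cl)(CC)CC
Why: Silylation masks the hydroxyl so that the Lewis acid binds the oxirane oxygen alone and is not chelated towards opening at C3.

Step 10
Reactants: 21 epoxy polyene
Product: 23 15-[(tert-butyldiphenylsilyl)oxy]labda-8(17),13E-diene-3β,19-diol (3S,4S,5R,9S,10R), via 19-O-TES bicycle 22 (not isolated)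
Conditions: MeAlCl2 (1.5 equiv), CH2Cl2, −94 → −78 °C; Et3N/MeOH quench; crude in AcOH/THF/H2O 3:1:1, rt
Reagents that add atoms: none
Why: Lewis‑acid epoxide‑initiated cation–olefin bicyclisation through a chair–chair fold.
- The oxirane opens with inversion at C4, so the Z‑CH2OSi group ends axial as C19 (4β) and the methyl equatorial.
- C3 is retained as the equatorial 3β‑OH.
- The E‑C5=C10 alkene gives the trans ring fusion (5α‑H, 10β‑Me).
- The allylsilane with C7 trans to C11 gives 9α‑H and, on loss of Me3Si, only the 8(17)‑alkene.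
- No cation is left to attack the C13 alkene; the labile TES ether is cleaved in the work‑up.

Step 11
Reactants: 23 diol
Product: 24 15-[(tert-butyldiphenylsilyl)oxy]-3β-hydroxylabda-8(17),13E-dien-19-al (3S,4R,5R,9S,10R)
Conditions: TEMPO (20 mol %), PhI(OAc)2 (1.1 equiv), CH2Cl2, rt
Reagents that add atoms: none
Why: Oxoammonium (TEMPO/BAIB) oxidation takes the primary C19 alcohol in preference to the secondary 3β‑OH; C4 is quaternary, so the aldehyde cannot epimerise or eliminate.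

Step 12
Reactants: 24 hydroxy aldehyde
Product: 25 3β-acetoxy-15-[(tert-butyldiphenylsilyl)oxy]labda-8(17),13E-dien-19-al
Conditions: Ac2O, pyridine, DMAP (cat.), CH2Cl2, 0 °C → rt
Reagents that add atoms: acetic anhydride, CC(=O)OC(C)=O
Why: DMAP‑catalysed acylation of the equatorial 3β‑OH; mild conditions avoid retro‑aldol opening of the β‑hydroxy aldehyde.

Step 13
Reactants: 25 silyl ether
Product: 26 3β-acetoxy-15-hydroxylabda-8(17),13E-dien-19-al (3S,4R,5R,9S,10R)
Conditions: HF·pyridine, pyridine, THF, 0 °C → rt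
Reagents that add atoms: none
Why: Buffered fluoride desilylation frees the allylic C15 alcohol without touching the acetate, the aldehyde or the alkenes.

**Compound list**
1 | geraniol | CC(C)=CCC/C(C)=C/CO | starting material
2 | tert‑butyl{[(2E)‑3,7‑dimethylocta‑2,6‑dien‑1‑yl]oxy}diphenylsilane | CC(C)=CCC/C(C)=C/CO[Si](c1ccccc1)(c1ccccc1)C(C)(C)C | intermediate
3 | tert‑butyl{[(2E)‑5‑(3,3‑dimethyloxiran‑2‑yl)‑3‑methylpent‑2‑en‑1‑yl]oxy}diphenylsilane (racemic, not isolated) | CC1(C)OC1CC/C(C)=C/CO[Si](c1ccccc1)(c1ccccc1)C(C)(C)C | intermediate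
4 | (4E)‑6‑[(tert‑butyldiphenylsilyl)oxy]‑4‑methylhex‑4‑enal | O=CCC/C(C)=C/CO[Si](c1ccccc1)(c1ccccc1)C(C)(C)C | intermediate
5 | (2‑bromoallyl)trimethylsilane | C=C(Br)C[Si](C)(C)C | starting material
6 | (6E)‑8‑[(tert‑butyldiphenylsilyl)oxy]‑6‑methyl‑2‑[(trimethylsilyl)methyl]octa‑1,6‑dien‑3‑ol (racemic) | C=C(C[Si](C)(C)C)C(O)CC/C(C)=C/CO[Si](c1ccccc1)(c1ccccc1)C(C)(C)C | intermediate
7 | vinyl acetate | C=COC(C)=O | starting material
8 | O‑vinyl ether of 6 (not isolated) | C=COC(CC/C(C)=C/CO[Si](c1ccccc1)(c1ccccc1)C(C)(C)C)C(=C)C[Si](C)(C)C | intermediate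
9 | (4Z,8E)‑10‑[(tert‑butyldiphenylsilyl)oxy]‑8‑methyl‑4‑[(trimethylsilyl)methyl]deca‑4,8‑dienal | O=CCC/C(C[Si](C)(C)C)=C/CC/C(C)=C/CO[Si](c1ccccc1)(c1ccccc1)C(C)(C)C | intermediate
10 | isopropenylmagnesium bromide | C=C(C)[Mg]Br | starting material
11 | (6Z,10E)‑12‑[(tert‑butyldiphenylsilyl)oxy]‑2,10‑dimethyl‑6‑[(trimethylsilyl)methyl]dodeca‑1,6,10‑trien‑3‑ol (racemic) | C=C(C)C(O)CC/C(C[Si](C)(C)C)=C/CC/C(C)=C/CO[Si](c1ccccc1)(c1ccccc1)C(C)(C)C | intermediate
12 | O‑vinyl ether of 11 (not isolated) | C=COC(CC/C(C[Si](C)(C)C)=C/CC/C(C)=C/CO[Si](c1ccccc1)(c1ccccc1)C(C)(C)C)C(C)=C | intermediate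
13 | (4E,8Z,12E)‑14‑[(tert‑butyldiphenylsilyl)oxy]‑4,12‑dimethyl‑8‑[(trimethylsilyl)methyl]tetradeca‑4,8,12‑trienal | O=CCC/C(C)=C/CC/C(C[Si](C)(C)C)=C/CC/C(C)=C/CO[Si](c1ccccc1)(c1ccccc1)C(C)(C)C | intermediate
14 | ethyltriphenylphosphonium bromide | CC[P+](c1ccccc1)(c1ccccc1)c1ccccc1.[Br-] | starting material
15 | formaldehyde (from paraformaldehyde) | C=O | starting material
16 | lithio betaine from 13 and the ethylidene ylide (diastereomer mixture, not isolated) | CC(C(O[Li])CC/C(C)=C/CC/C(C[Si](C)(C)C)=C/CC/C(C)=C/CO[Si](c1ccccc1)(c1ccccc1)C(C)(C)C)[P+](c1ccccc1)(c1ccccc1)c1ccccc1.[Br-] | intermediate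
17 | β‑oxido ylide (not isolated) | CC(C(O[Li])CC/C(C)=C/CC/C(C[Si](C)(C)C)=C/CC/C(C)=C/CO[Si](c1ccccc1)(c1ccccc1)C(C)(C)C)=P(c1ccccc1)(c1ccccc1)c1ccccc1 | intermediate
18 | dioxido phosphonium adduct of 17 and formaldehyde (not isolated) | CC(CO[Li])(C([O-])CC/C(C)=C/CC/C(C[Si](C)(C)C)=C/CC/C(C)=C/CO[Si](c1ccccc1)(c1ccccc1)C(C)(C)C)[P+](c1ccccc1)(c1ccccc1)c1ccccc1 | intermediate
19 | (2Z,6E,10Z,14E)‑16‑[(tert‑butyldiphenylsilyl)oxy]‑2,6,14‑trimethyl‑10‑[(trimethylsilyl)methyl]hexadeca‑2,6,10,14‑tetraen‑1‑ol | OC/C(C)=C\CC/C(C)=C/CC/C(C[Si](C)(C)C)=C/CC/C(C)=C/CO[Si](c1ccccc1)(c1ccccc1)C(C)(C)C | intermediate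
20 | {(2R,3S)‑3‑[(3E,7Z,11E)‑13‑[(tert‑butyldiphenylsilyl)oxy]‑3,11‑dimethyl‑7‑[(trimethylsilyl)methyl]trideca‑3,7,11‑trien‑1‑yl]‑2‑methyloxiran‑2‑yl}methanol | CC(C)(C)[Si](c1ccccc1)(c1ccccc1)OC/C=C(C)/CC/C=C(C[Si](C)(C)C)/CC/C=C(C)/CC[C@@H]1O[C@]1(C)CO | intermediate
21 | triethylsilyl ether of 20, (2R,3S)‑oxirane | CC(C)(C)[Si](c1ccccc1)(c1ccccc1)OC/C=C(C)/CC/C=C(C[Si](C)(C)C)/CC/C=C(C)/CC[C@@H]1O[C@]1(C)CO[Si](CC)(CC)CC | intermediate
22 | 15‑[(tert‑butyldiphenylsilyl)oxy]‑19‑[(triethylsilyl)oxy]labda‑8(17),13E‑dien‑3β‑ol, (3S,4S,5R,9S,10R) (not isolated) | C=C1CC[C@H]2[C@@](C)(CO[Si](CC)(CC)CC)[C@@H](O)CC[C@]2(C)[C@H]1CC/C(C)=C/CO[Si](c1ccccc1)(c1ccccc1)C(C)(C)C | intermediate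
23 | 15‑[(tert‑butyldiphenylsilyl)oxy]labda‑8(17),13E‑diene‑3β,19‑diol, (3S,4S,5R,9S,10R) | C=C1CC[C@H]2[C@@](C)(CO)[C@@H](O)CC[C@]2(C)[C@H]1CC/C(C)=C/CO[Si](c1ccccc1)(c1ccccc1)C(C)(C)C | intermediate
24 | 15‑[(tert‑butyldiphenylsilyl)oxy]‑3β‑hydroxylabda‑8(17),13E‑dien‑19‑al, (3S,4R,5R,9S,10R) | C=C1CC[C@H]2[C@@](C)(C=O)[C@@H](O)CC[C@]2(C)[C@H]1CC/C(C)=C/CO[Si](c1ccccc1)(c1ccccc1)C(C)(C)C | intermediate
25 | 3β‑acetoxy‑15‑[(tert‑butyldiphenylsilyl)oxy]labda‑8(17),13E‑dien‑19‑al, (3S,4R,5R,9S,10R) | C=C1CC[C@H]2[C@@](C)(C=O)[C@@H](OC(C)=O)CC[C@]2(C)[C@H]1CC/C(C)=C/CO[Si](c1ccccc1)(c1ccccc1)C(C)(C)C | intermediate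
26 | 3β‑acetoxy‑15‑hydroxylabda‑8(17),13E‑dien‑19‑al, (3S,4R,5R,9S,10R) (CNP0185120.1) | C=C1CC[C@H]2[C@@](C)(C=O)[C@@H](OC(C)=O)CC[C@]2(C)[C@H]1CC/C(C)=C/CO | target

**Step count:** 13 steps in total; the longest linear sequence is 13 steps (geraniol → 26).

**Three steps most likely to fail, with fallbacks**

Step 10 (bicyclisation). The silyloxymethyl group makes the tertiary oxirane carbon less willing to ionise, so 1,2‑shift to a β‑silyloxy aldehyde, 5‑exo opening at C3 or protodesilylation may compete. The fallback sets out from epoxy alcohol 20 and omits step 9. The free epoxy alcohol is cyclised by hydrogen‑bond activation in hexafluoroisopropanol with catalytic Ph4PBF4 at 0 °C, with no metal Lewis acid and hence no chelate steering the opening to C3. It comes back to the route at diol 23 directly and makes no compound outside the list (F0).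

Step 7 (β‑oxido‑ylide olefination). The yield or Z‑purity may be poor on this enolisable, polyfunctional aldehyde. The fallback sets out from trienal 13. Still–Gennari olefination with methyl 2‑[bis(2,2,2‑trifluoroethoxy)phosphoryl]propanoate (KHMDS, 18‑crown‑6, THF, −78 °C) gives methyl (2Z,6E,10Z,14E)‑16‑[(tert‑butyldiphenylsilyl)oxy]‑2,6,14‑trimethyl‑10‑[(trimethylsilyl)methyl]hexadeca‑2,6,10,14‑tetraenoate F1. DIBAL‑H reduction (CH2Cl2, −78 °C) then returns to the route at allylic alcohol 19, at the cost of one extra step.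

Step 4 (transfer vinylation and Claisen on the silylmethyl allylic alcohol; step 6 is the same reaction on a less sensitive substrate). The iridium catalyst may isomerise the allylic alcohol, or the vinyl ether may form poorly at the hindered carbinol. The fallback sets out from alcohol 6. Eschenmoser–Claisen rearrangement with N,N‑dimethylacetamide dimethyl acetal (xylene, 140 °C, neutral) gives (4Z,8E)‑10‑[(tert‑butyldiphenylsilyl)oxy]‑N,N,8‑trimethyl‑4‑[(trimethylsilyl)methyl]deca‑4,8‑dienamide F2. Reduction of the amide with Cp2Zr(H)Cl (THF, rt) then returns to the route at aldehyde 9.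

**Further compounds**
F1 | step 7 | methyl (2Z,6E,10Z,14E)‑16‑[(tert‑butyldiphenylsilyl)oxy]‑2,6,14‑trimethyl‑10‑[(trimethylsilyl)methyl]hexadeca‑2,6,10,14‑tetraenoate | COC(=O)/C(C)=C\CC/C(C)=C/CC/C(C[Si](C)(C)C)=C/CC/C(C)=C/CO[Si](c1ccccc1)(c1ccccc1)C(C)(C)C
F2 | step 4 | (4Z,8E)‑10‑[(tert‑butyldiphenylsilyl)oxy]‑N,N,8‑trimethyl‑4‑[(trimethylsilyl)methyl]deca‑4,8‑dienamide | CN(C)C(=O)CC/C(C[Si](C)(C)C)=C/CC/C(C)=C/CO[Si](c1ccccc1)(c1ccccc1)C(C)(C)C
F0 | step 10 | none | none
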